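**Retrosynthetic overview**

1. Lactone atoms are numbered O1, C2(=O), C3(=CH2), C4(CO2H), C5(alkyl), with C4/C5 cis. C2 of the single five-membered lactone ring lies between O1 and the methylene-bearing C3, so the ring is a terminal alkyne (C3 and its CH2), the C5 hydroxyl and one CO. It is closed by palladium cyclocarbonylation, with no enolate next to the cis C4 centre.
2. After the ring: the C4 carboxyl comes from CH2OPMB (DDQ, then nitroxyl oxidation); HF then frees the side-chain carbinol.
3. The alkynol precursor comes from a terminal epoxide and a C14 Grignard reagent (Cu catalysis); the chain is built from 11-bromoundec-1-ene and (S)-propylene oxide.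
4. The epoxide comes from one Sharpless epoxide of mono-PMB (E)-butenediol opened by an alkynylalane. Epoxidation fixes C5 and the invertive opening fixes C4, so the cis pair does not depend on an allenylmetal addition to an unbranched aldehyde, where syn control is uncertain.
5. Ring order: the lactone is the only ring and is formed in step 11.

Key step: step 11

Remark: (E)-but-2-ene-1,4-diol, 11-bromoundec-1-ene and (S)-propylene oxide are taken as bought; the primary oxygen is carried as a PMB ether (no silyl migration in the alkoxide steps, oxidative removal) and the remote carbinol as a TBS ether (removed by HF at the end).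

**Route**

Step 1
Reactants: 1 11-bromoundec-1-ene; 2 (S)-propylene oxide
Product: 4 (2S)-tetradec-13-en-2-ol, via undec-10-enylmagnesium bromide 3 (not isolated)
Conditions: Mg, THF, 40 °C; then CuI (10 mol%), 2, THF, −30 to 0 °C; aq. NH4Cl
Reagents that add atoms: none
Why: Cu-catalysed Grignard opening of a monosubstituted epoxide is an SN2 attack at the CH2 terminus, so the (S) carbinol centre of 2 is carried over untouched and becomes the side-chain stereocentre.

Step 2
Reactants: 4 (2S)-tetradec-13-en-2-ol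
Product: 5 tert-butyldimethyl{[(2S)-tetradec-13-en-2-yl]oxy}silane
Conditions: TBSCl, imidazole, DMF, rt
Reagents that add atoms: tert-butyldimethylsilyl chloride, CC(C)(C)[Si](C)(C)Cl
Why: Imidazole-promoted silylation of a secondary alcohol gives a silyl ether that should survive the Grignard, alkoxide, palladium and oxidation steps that follow.

Step 3
Reactants: 5 tert-butyldimethyl{[(2S)-tetradec-13-en-2-yl]oxy}silane
Product: 7 (13S)-13-[(tert-butyldimethylsilyl)oxy]tetradecan-1-ol, via B-alkyl-9-BBN adduct 6 (not isolated)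
Conditions: 9-BBN, THF, 0 °C to rt; then NaOH, H2O2, H2O, 0 °C to rt
Reagents that add atoms: hydrogen peroxide, OO
Why: Hydroboration–oxidation of a terminal alkene with 9-BBN places the hydroxyl on the terminal carbon (anti-Markovnikov).

Step 4
Reactants: 7 (13S)-13-[(tert-butyldimethylsilyl)oxy]tetradecan-1-ol
Product: 8 {[(2S)-14-bromotetradecan-2-yl]oxy}(tert-butyl)dimethylsilane
Conditions: CBr4, PPh3, CH2Cl2, 0 °C
Reagents that add atoms: carbon tetrabromide, BrC(Br)(Br)Br
Why: The Appel reaction turns the primary alcohol into the bromide under neutral conditions that leave the secondary silyl ether alone.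

Step 5
Reactants: 9 (E)-but-2-ene-1,4-diol
Product: 10 (E)-4-[(4-methoxybenzyl)oxy]but-2-en-1-ol
Conditions: NaH (1 equiv), PMBCl, n-Bu4NI (cat.), THF/DMF, 0 °C to rt; 9 in threefold excess
Reagents that add atoms: 4-methoxybenzyl chloride, COc1ccc(CCl)cc1
Why: Williamson etherification of a symmetric diol used in excess should stop at the mono-ether, and the unreacted diol is washed out with water.

Step 6
Reactants: 10 (E)-4-[(4-methoxybenzyl)oxy]but-2-en-1-ol
Product: 11 [(2S,3S)-3-{[(4-methoxybenzyl)oxy]methyl}oxiran-2-yl]methanol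
Conditions: Ti(O-i-Pr)4 (10 mol%), L-(+)-diethyl tartrate (12 mol%), t-BuOOH, 4 Å molecular sieves, CH2Cl2, −20 °C
Reagents that add atoms: tert-butyl hydroperoxide, CC(C)(C)OO
Why: Sharpless asymmetric epoxidation of an (E)-allylic alcohol with the L-(+)-tartrate titanium catalyst should give the (2S,3S) epoxide by reagent control, and its hydroxymethyl-bearing carbon becomes C5 of the lactone.

Step 7
Reactants: 11 [(2S,3S)-3-{[(4-methoxybenzyl)oxy]methyl}oxiran-2-yl]methanol; 12 ethynyltrimethylsilane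
Product: 15 (2R,3R)-3-{[(4-methoxybenzyl)oxy]methyl}-5-(trimethylsilyl)pent-4-yne-1,2-diol, via lithium (trimethylsilyl)acetylide 13 (not isolated), via diethyl[(trimethylsilyl)ethynyl]aluminium 14 (not isolated)
Conditions: 12, n-BuLi, toluene, −78 to 0 °C; Et2AlCl, 0 °C; then 11, toluene, 0 °C to rt; aq. potassium sodium tartrate
Reagents that add atoms: none
Why: Alkynylalanes open 2,3-epoxy alcohols through the aluminium alkoxide at the epoxide carbon remote from the hydroxymethyl group (C3) with inversion, which sets the future C4 centre by stereospecific SN2 opening while the carbinol carbon keeps its configuration.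

Step 8
Reactants: 15 (2R,3R)-3-{[(4-methoxybenzyl)oxy]methyl}-5-(trimethylsilyl)pent-4-yne-1,2-diol
Product: 17 (2R)-2-{(2R)-1-[(4-methoxybenzyl)oxy]-4-(trimethylsilyl)but-3-yn-2-yl}oxirane, via primary tosylate 16 (not isolated)
Conditions: NaH (2.2 equiv), N-tosylimidazole, THF, 0 °C to rt
Reagents that add atoms: none
Why: One-pot epoxide formation from a terminal 1,2-diol: the primary alkoxide is sulfonylated first and the secondary alkoxide displaces it (3-exo-tet), so the carbinol configuration is retained; the PMB ether cannot migrate and the C-silyl group shields the alkyne CH from the base.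

Step 9
Reactants: 8 {[(2S)-14-bromotetradecan-2-yl]oxy}(tert-butyl)dimethylsilane; 17 (2R)-2-{(2R)-1-[(4-methoxybenzyl)oxy]-4-(trimethylsilyl)but-3-yn-2-yl}oxirane
Product: 19 (2R,3S,17S)-17-[(tert-butyldimethylsilyl)oxy]-1-[(4-methoxybenzyl)oxy]-2-[(trimethylsilyl)ethynyl]octadecan-3-ol, via Grignard reagent 18 (not isolated)
Conditions: 8, Mg, THF, 45 °C; then CuI (10 mol%), 17, THF, −40 to 0 °C; aq. NH4Cl
Reagents that add atoms: none
Why: Cu-catalysed Grignard opening of the terminal epoxide at its CH2 carbon joins the two fragments by an sp3–sp3 bond without touching either stereocentre of 17.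

Step 10
Reactants: 19 (2R,3S,17S)-17-[(tert-butyldimethylsilyl)oxy]-1-[(4-methoxybenzyl)oxy]-2-[(trimethylsilyl)ethynyl]octadecan-3-ol
Product: 20 (2R,3S,17S)-17-[(tert-butyldimethylsilyl)oxy]-2-ethynyl-1-[(4-methoxybenzyl)oxy]octadecan-3-ol
Conditions: K2CO3 (0.2 equiv), MeOH, rt
Reagents that add atoms: none
Why: Methanolysis of the alkynyl C–Si bond with catalytic carbonate frees the terminal alkyne and leaves the O-silyl and PMB ethers intact.

Step 11
Reactants: 20 (2R,3S,17S)-17-[(tert-butyldimethylsilyl)oxy]-2-ethynyl-1-[(4-methoxybenzyl)oxy]octadecan-3-ol; 21 carbon monoxide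
Product: 24 (4R,5S)-5-{(14S)-14-[(tert-butyldimethylsilyl)oxy]pentadecyl}-4-{[(4-methoxybenzyl)oxy]methyl}-3-methylideneoxolan-2-one, via alkoxycarbonylpalladium chloride 22 (not isolated), via vinylpalladium chloride 23 (not isolated)
Conditions: PdCl2 (5 mol%), SnCl2 (5 mol%), PPh3 (10 mol%), CO (7 atm), MeCN, 75 °C
Reagents that add atoms: none
Why: Divalent palladium takes up CO and the hydroxyl on the future C5 to give alkoxycarbonyl complex 22 (O1–C2 formed), the tethered terminal alkyne inserts syn into the Pd–acyl bond to give 23 (C2–C3 formed), and protonolysis of the vinyl–Pd bond by the HCl released in the first event frees 24 and returns the catalyst. The closest known reaction type is the PdCl2/SnCl2/PPh3 cyclocarbonylation of but-3-yn-1-ols to α-methylene-γ-butyrolactones, which accepts secondary alcohols branched at the propargylic carbon. The lactone ring closes by a 5-exo-dig acylpalladation, and the former alkyne CH becomes the exocyclic methylene. No stereocentre is made: C4 and C5 arrive cis from 20 and should not epimerise, because no base or enolate is involved and C4 carries only an ether-bearing CH2 group, so the alkene has no reason to move into the ring. The step needs chemoselectivity for the one free hydroxyl, which is secured by the PMB ether on the C4 hydroxymethyl oxygen (a second homopropargylic hydroxyl there would give the isomeric lactone) and by the silyl ether on the remote carbinol.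

Step 12
Reactants: 24 (4R,5S)-5-{(14S)-14-[(tert-butyldimethylsilyl)oxy]pentadecyl}-4-{[(4-methoxybenzyl)oxy]methyl}-3-methylideneoxolan-2-one
Product: 25 (4R,5S)-5-{(14S)-14-[(tert-butyldimethylsilyl)oxy]pentadecyl}-4-(hydroxymethyl)-3-methylideneoxolan-2-one
Conditions: DDQ, CH2Cl2/pH 7 phosphate buffer, 0 °C
Reagents that add atoms: none
Why: DDQ oxidises only the electron-rich benzylic ether, whose hemiacetal hydrolyses to the primary alcohol; the electron-poor methylene lactone and the silyl ether are inert under these buffered neutral conditions.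

Step 13
Reactants: 25 (4R,5S)-5-{(14S)-14-[(tert-butyldimethylsilyl)oxy]pentadecyl}-4-(hydroxymethyl)-3-methylideneoxolan-2-one
Product: 27 (2S,3S)-2-{(14S)-14-[(tert-butyldimethylsilyl)oxy]pentadecyl}-4-methylidene-5-oxooxolane-3-carboxylic acid, via aldehyde 26 (not isolated)
Conditions: TEMPO (20 mol%), PhI(OAc)2 (2.5 equiv), MeCN/H2O 1:1, 0 °C to rt
Reagents that add atoms: water, O
Why: Oxoammonium (TEMPO) oxidation takes the primary alcohol to aldehyde 26, whose hydrate is oxidised on to the acid in the same weakly acidic, base-free medium, which is the best chance of keeping the cis C4 centre.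

Step 14
Reactants: 27 (2S,3S)-2-{(14S)-14-[(tert-butyldimethylsilyl)oxy]pentadecyl}-4-methylidene-5-oxooxolane-3-carboxylic acid
Product: 28 (2S,3S)-2-[(14S)-14-hydroxypentadecyl]-4-methylidene-5-oxooxolane-3-carboxylic acid
Conditions: HF·pyridine, THF, 0 °C to rt
Reagents that add atoms: none
Why: Fluoride-driven cleavage of the secondary silyl ether under acidic conditions should free the carbinol without adding to, isomerising or epimerising the methylene lactone acid.

**Compound list**

1 | 11-bromoundec-1-ene | C=CCCCCCCCCCBr | starting material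
2 | (S)-propylene oxide, (2S)-2-methyloxirane | C[C@H]1CO1 | starting material
3 | undec-10-enylmagnesium bromide | C=CCCCCCCCCC[Mg]Br | intermediate
4 | (2S)-tetradec-13-en-2-ol | C[C@H](O)CCCCCCCCCCC=C | intermediate
5 | tert-butyldimethyl{[(2S)-tetradec-13-en-2-yl]oxy}silane | C[C@H](O[Si](C)(C)C(C)(C)C)CCCCCCCCCCC=C | intermediate
6 | 9-{(13S)-13-[(tert-butyldimethylsilyl)oxy]tetradecyl}-9-borabicyclo[3.3.1]nonane | C[C@H](O[Si](C)(C)C(C)(C)C)CCCCCCCCCCCCB1C2CCCC1CCC2 | intermediate
7 | (13S)-13-[(tert-butyldimethylsilyl)oxy]tetradecan-1-ol | C[C@H](O[Si](C)(C)C(C)(C)C)CCCCCCCCCCCCO | intermediate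
8 | {[(2S)-14-bromotetradecan-2-yl]oxy}(tert-butyl)dimethylsilane | C[C@H](O[Si](C)(C)C(C)(C)C)CCCCCCCCCCCCBr | intermediate
9 | (E)-but-2-ene-1,4-diol | OC/C=C/CO | starting material
10 | (E)-4-[(4-methoxybenzyl)oxy]but-2-en-1-ol | OC/C=C/COCc1ccc(OC)cc1 | intermediate
11 | [(2S,3S)-3-{[(4-methoxybenzyl)oxy]methyl}oxiran-2-yl]methanol | OC[C@@H]1O[C@H]1COCc1ccc(OC)cc1 | intermediate
12 | ethynyltrimethylsilane | C#C[Si](C)(C)C | starting material
13 | lithium (trimethylsilyl)acetylide | [Li]C#C[Si](C)(C)C | intermediate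
14 | diethyl[(trimethylsilyl)ethynyl]aluminium | CC[Al](CC)C#C[Si](C)(C)C | intermediate
15 | (2R,3R)-3-{[(4-methoxybenzyl)oxy]methyl}-5-(trimethylsilyl)pent-4-yne-1,2-diol | C[Si](C)(C)C#C[C@H](COCc1ccc(OC)cc1)[C@@H](O)CO | intermediate
16 | (2R,3R)-2-hydroxy-3-{[(4-methoxybenzyl)oxy]methyl}-5-(trimethylsilyl)pent-4-yn-1-yl 4-methylbenzenesulfonate (present as its sodium alkoxide) | C[Si](C)(C)C#C[C@H](COCc1ccc(OC)cc1)[C@@H](O)COS(=O)(=O)c1ccc(C)cc1 | intermediate
17 | (2R)-2-{(2R)-1-[(4-methoxybenzyl)oxy]-4-(trimethylsilyl)but-3-yn-2-yl}oxirane | C[Si](C)(C)C#C[C@H](COCc1ccc(OC)cc1)[C@@H]1CO1 | intermediate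
18 | {(13S)-13-[(tert-butyldimethylsilyl)oxy]tetradecyl}magnesium bromide | C[C@H](O[Si](C)(C)C(C)(C)C)CCCCCCCCCCCC[Mg]Br | intermediate
19 | (2R,3S,17S)-17-[(tert-butyldimethylsilyl)oxy]-1-[(4-methoxybenzyl)oxy]-2-[(trimethylsilyl)ethynyl]octadecan-3-ol | C[Si](C)(C)C#C[C@H](COCc1ccc(OC)cc1)[C@@H](O)CCCCCCCCCCCCC[C@H](C)O[Si](C)(C)C(C)(C)C | intermediate
20 | (2R,3S,17S)-17-[(tert-butyldimethylsilyl)oxy]-2-ethynyl-1-[(4-methoxybenzyl)oxy]octadecan-3-ol (key-step precursor) | C#C[C@H](COCc1ccc(OC)cc1)[C@@H](O)CCCCCCCCCCCCC[C@H](C)O[Si](C)(C)C(C)(C)C | intermediate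
21 | carbon monoxide | [C-]#[O+] | starting material
22 | chloro{[(2R,3S,17S)-17-[(tert-butyldimethylsilyl)oxy]-2-ethynyl-1-[(4-methoxybenzyl)oxy]octadecan-3-yl]oxycarbonyl}palladium (phosphine ligands not drawn) | C#C[C@H](COCc1ccc(OC)cc1)[C@@H](OC(=O)[Pd]Cl)CCCCCCCCCCCCC[C@H](C)O[Si](C)(C)C(C)(C)C | intermediate
23 | chloro{(Z)-[(4R,5S)-5-{(14S)-14-[(tert-butyldimethylsilyl)oxy]pentadecyl}-4-{[(4-methoxybenzyl)oxy]methyl}-2-oxooxolan-3-ylidene]methyl}palladium (phosphine ligands not drawn) | Cl[Pd]/C=C1\C(=O)O[C@@H](CCCCCCCCCCCCC[C@H](C)O[Si](C)(C)C(C)(C)C)[C@H]1COCc1ccc(OC)cc1 | intermediate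
24 | (4R,5S)-5-{(14S)-14-[(tert-butyldimethylsilyl)oxy]pentadecyl}-4-{[(4-methoxybenzyl)oxy]methyl}-3-methylideneoxolan-2-one (key-step product) | C=C1C(=O)O[C@@H](CCCCCCCCCCCCC[C@H](C)O[Si](C)(C)C(C)(C)C)[C@H]1COCc1ccc(OC)cc1 | intermediate
25 | (4R,5S)-5-{(14S)-14-[(tert-butyldimethylsilyl)oxy]pentadecyl}-4-(hydroxymethyl)-3-methylideneoxolan-2-one | C=C1C(=O)O[C@@H](CCCCCCCCCCCCC[C@H](C)O[Si](C)(C)C(C)(C)C)[C@H]1CO | intermediate
26 | (2S,3S)-2-{(14S)-14-[(tert-butyldimethylsilyl)oxy]pentadecyl}-4-methylidene-5-oxooxolane-3-carbaldehyde | C=C1C(=O)O[C@@H](CCCCCCCCCCCCC[C@H](C)O[Si](C)(C)C(C)(C)C)[C@H]1C=O | intermediate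
27 | (2S,3S)-2-{(14S)-14-[(tert-butyldimethylsilyl)oxy]pentadecyl}-4-methylidene-5-oxooxolane-3-carboxylic acid | C=C1C(=O)O[C@@H](CCCCCCCCCCCCC[C@H](C)O[Si](C)(C)C(C)(C)C)[C@H]1C(=O)O | intermediate
28 | (2S,3S)-2-[(14S)-14-hydroxypentadecyl]-4-methylidene-5-oxooxolane-3-carboxylic acid | C=C1C(=O)O[C@@H](CCCCCCCCCCCCC[C@H](C)O)[C@H]1C(=O)O | target

**Step count**

Total: 14 steps. Longest linear sequence: 10 steps (steps 5–14 from 9; equally steps 1–4 and 9–14 from 1).

**Steps most likely to fail**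

Step 11. The cyclocarbonylation may stall through alkyne oligomerisation or reduction of the catalyst to metal. The tin chloride may also strip the PMB ether, so that the primary hydroxyl cyclises instead. The fallback sets out from 20 and returns at 24, and brings in the lactone carbonyl by oxidation instead of CO:
- Ruthenium-catalysed oxidative cyclisation of the homopropargylic alcohol (CpRuCl(cod), P(2-furyl)3, N-hydroxysuccinimide, n-Bu4NBr, NaHCO3, DMF/H2O, 95 °C) proceeds by way of a vinylidene and a cyclic oxacarbene. It would give the saturated cis lactone (4R,5S)-5-{(14S)-14-[(tert-butyldimethylsilyl)oxy]pentadecyl}-4-{[(4-methoxybenzyl)oxy]methyl}oxolan-2-one F1.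
- Its lithium enolate at C3 (LiN(SiMe3)2, THF, −78 °C) would be trapped with Me2N=CH2 iodide (Eschenmoser's salt) to give the Mannich base, the 3-[(dimethylamino)methyl] lactone F2.
- Methylation (MeI, MeOH, rt) would give the trimethylammonium iodide F3, and a wash with aqueous NaHCO3 would eliminate trimethylamine to give 24.
- An enolate is tolerable at this stage because C4 carries no acidic hydrogen while it bears only CH2OPMB.

Step 13. While the oxidation passes through aldehyde 26, C4 may epimerise from cis to trans, the exocyclic alkene may migrate into the ring, or the hydroxymethyl lactone may undergo acyl migration to the primary oxygen. The fallback sets out from 24 and returns at 27; it masks the methylene group so that C4–H is no longer allylic during the oxidation: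
- Conjugate addition of thiophenol (PhSH, Et3N cat., THF, 0 °C) would give the 3-[(phenylsulfanyl)methyl] lactone PMB ether F4.
- DDQ (CH2Cl2/pH 7 buffer) would give the 4-(hydroxymethyl)-3-[(phenylsulfanyl)methyl] lactone F5.
- TEMPO/PhI(OAc)2 in MeCN/H2O, which tolerates aryl sulfides, would give the sulfide acid, the 4-[(phenylsulfanyl)methyl]-5-oxooxolane-3-carboxylic acid F6.
- mCPBA (1 equiv, CH2Cl2, −78 °C) would give the sulfoxide acid F7, and thermal syn elimination (toluene, 110 °C) would give back the methylene group and deliver 27.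

Step 7. The ether oxygen on the neighbouring CH2 may slow attack at the desired epoxide carbon enough for the alkynyl group to enter at the carbon next to the free hydroxymethyl group, or chloride may open the epoxide. The fallback sets out from 11 and returns at 15; it removes the regiochemical question by using a C2-symmetric epoxide:
- DDQ (CH2Cl2/H2O) would cleave the PMB ether to give (2S,3S)-oxirane-2,3-diyldimethanol F8, in which both epoxide carbons are equivalent.
- Excess alane 14 (toluene, 0 °C to rt) would then give one triol, (2R,3R)-3-(hydroxymethyl)-5-(trimethylsilyl)pent-4-yne-1,2-diol F9.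
- 2,2-Dimethoxypropane with pyridinium p-toluenesulfonate would cap the terminal 1,2-diol as the five-membered acetonide, (2R)-2-[(4R)-2,2-dimethyl-1,3-dioxolan-4-yl]-4-(trimethylsilyl)but-3-yn-1-ol F10.
- NaH, PMBCl and n-Bu4NI (THF) would give the PMB ether, (4R)-4-{(2R)-1-[(4-methoxybenzyl)oxy]-4-(trimethylsilyl)but-3-yn-2-yl}-2,2-dimethyl-1,3-dioxolane F11.
- Aqueous acetic acid (rt) would release diol 15.

**Further compounds**

F1 | step 11 | (4R,5S)-5-{(14S)-14-[(tert-butyldimethylsilyl)oxy]pentadecyl}-4-{[(4-methoxybenzyl)oxy]methyl}oxolan-2-one | C1C(=O)O[C@@H](CCCCCCCCCCCCC[C@H](C)O[Si](C)(C)C(C)(C)C)[C@H]1COCc1ccc(OC)cc1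
F2 | step 11 | (4R,5S)-5-{(14S)-14-[(tert-butyldimethylsilyl)oxy]pentadecyl}-3-[(dimethylamino)methyl]-4-{[(4-methoxybenzyl)oxy]methyl}oxolan-2-one (C3 epimers) | CN(C)CC1C(=O)O[C@@H](CCCCCCCCCCCCC[C@H](C)O[Si](C)(C)C(C)(C)C)[C@H]1COCc1ccc(OC)cc1
F3 | step 11 | {[(4R,5S)-5-{(14S)-14-[(tert-butyldimethylsilyl)oxy]pentadecyl}-4-{[(4-methoxybenzyl)oxy]methyl}-2-oxooxolan-3-yl]methyl}trimethylammonium iodide (C3 epimers) | C[N+](C)(C)CC1C(=O)O[C@@H](CCCCCCCCCCCCC[C@H](C)O[Si](C)(C)C(C)(C)C)[C@H]1COCc1ccc(OC)cc1.[I-]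
F4 | step 13 | (4R,5S)-5-{(14S)-14-[(tert-butyldimethylsilyl)oxy]pentadecyl}-4-{[(4-methoxybenzyl)oxy]methyl}-3-[(phenylsulfanyl)methyl]oxolan-2-one (C3 epimers) | c1ccccc1SCC1C(=O)O[C@@H](CCCCCCCCCCCCC[C@H](C)O[Si](C)(C)C(C)(C)C)[C@H]1COCc1ccc(OC)cc1
F5 | step 13 | (4R,5S)-5-{(14S)-14-[(tert-butyldimethylsilyl)oxy]pentadecyl}-4-(hydroxymethyl)-3-[(phenylsulfanyl)methyl]oxolan-2-one (C3 epimers) | c1ccccc1SCC1C(=O)O[C@@H](CCCCCCCCCCCCC[C@H](C)O[Si](C)(C)C(C)(C)C)[C@H]1CO
F6 | step 13 | (2S,3S)-2-{(14S)-14-[(tert-butyldimethylsilyl)oxy]pentadecyl}-5-oxo-4-[(phenylsulfanyl)methyl]oxolane-3-carboxylic acid (C4 epimers) | c1ccccc1SCC1C(=O)O[C@@H](CCCCCCCCCCCCC[C@H](C)O[Si](C)(C)C(C)(C)C)[C@H]1C(=O)O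
F7 | step 13 | (2S,3S)-2-{(14S)-14-[(tert-butyldimethylsilyl)oxy]pentadecyl}-5-oxo-4-[(phenylsulfinyl)methyl]oxolane-3-carboxylic acid (C4 and sulfur epimers) | O=S(c1ccccc1)CC1C(=O)O[C@@H](CCCCCCCCCCCCC[C@H](C)O[Si](C)(C)C(C)(C)C)[C@H]1C(=O)O
F8 | step 7 | (2S,3S)-oxirane-2,3-diyldimethanol | OC[C@@H]1O[C@H]1CO
F9 | step 7 | (2R,3R)-3-(hydroxymethyl)-5-(trimethylsilyl)pent-4-yne-1,2-diol | C[Si](C)(C)C#C[C@H](CO)[C@@H](O)CO
F10 | step 7 | (2R)-2-[(4R)-2,2-dimethyl-1,3-dioxolan-4-yl]-4-(trimethylsilyl)but-3-yn-1-ol | C[Si](C)(C)C#C[C@H](CO)[C@@H]1COC(C)(C)O1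
F11 | step 7 | (4R)-4-{(2R)-1-[(4-methoxybenzyl)oxy]-4-(trimethylsilyl)but-3-yn-2-yl}-2,2-dimethyl-1,3-dioxolane | C[Si](C)(C)C#C[C@H](COCc1ccc(OC)cc1)[C@@H]1COC(C)(C)O1
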